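## Structural features

The target is the umbelliferone (7-hydroxycoumarin) ether of a C15 bicyclic alcohol, a trans-fused decalin of the ent-drimane type; drimane labels are used throughout (C1–C10 ring carbons, C11 = the OCH2 group on C9, C12 = the exocyclic CH2 on C8), also for acyclic precursors. Ring A (C1–C5, C10) is saturated and carries the secondary alcohol at C3 (S) beside the gem-dimethyl carbon C4; ring B (C5–C10) holds a cross-ring 1,3-diene, endocyclic C6=C7 conjugated with exocyclic C8=C12 and locked s-trans. The rings share C5 (S, H) and the quaternary C10 (R, methyl); C9 (R) carries the CH2O–aryl arm cis to the C10 methyl, so C5, C10 and C9 are contiguous stereocentres, and the C3 hydroxyl is axial (cis to H-5, trans to the C10 methyl). Fragile groups are the coumarin lactone (hydride, hydroxide, organometallics), the diene (acid moves it into conjugation; a carbonyl on C9 makes H-9 acidic and invites migration of C8=C12 to C8=C9) and the hindered C3 carbinol. The real difficulty is threefold: the trans-decalin with quaternary C10 between C5 and C9, the placement of both double bonds exactly at C6=C7 and C8=C12, and the axial C3–OH, which a chair-folded epoxy-polyene cyclisation does not give. The feature exploited is that ring B is a cyclohexene (C6=C7) whose C8 is sp2 with an exocyclic methylene, which is the retron of a [4+2] cycloaddition between a vinylallene C5=C6–C7=C8=C12 and an alkene C9=C10; the cis C9/C10 relationship is the imprint of an (E)-trisubstituted geranyl-type alkene, and ring A is then only the tether C4–C3–C2–C1.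

## Logic of the disconnections

**17 ⇒ 15 + 16.** The O–C11 aryl ether bond is cut. This keeps the hydride- and base-sensitive lactone of 16 out of every reductive step and leaves a C15 diol. The forward step must etherify the primary C11–OH selectively over the hindered axial C3–OH under neutral conditions that spare the diene.

**15 ⇒ 14.** No skeletal bond is cut; C11 is taken back to the ester level. The ester is the activating group of the key step and protects C11 while C3 is adjusted. The forward reduction must not move C8=C12 into conjugation.

**14 ⇒ 13 ⇒ 12 ⇒ 11.** Only the C3–H/C3–O configuration is changed, by way of the C3 ketone. The key step is expected to place the C3 oxygen equatorial (3R), so the axial 3S epimer is reached afterwards by equatorial hydride delivery to 13. The demand is a bulky hydride that leaves the ester alone, and a silyl ether removable without base (H-9 of the β,γ-unsaturated ester is acidic).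

**11 ⇒ 10.** The bonds C5–C10 and C8–C9 are cut: both rings, the stereotriad C5/C10/C9 and the C6=C7/C8=C12 diene go back to one acyclic vinylallene-enoate with a single stereocentre. The forward step must run through the endo transition state (trans fusion) and through the tether chair with the C3 silyloxy group equatorial, and the allene must tolerate the Lewis acid.

**10 ⇒ 8 + 9.** The C6–C7 single bond between the alkene and the allene is cut. This separates the three-carbon allene unit (C7, C8, C12) as a propargylic electrophile from an (E)-alkenylboronate. The forward coupling must proceed with SN2′ transposition (allene, not skipped enyne) and keep the C5=C6 geometry.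

**8 ⇒ 6 + 7 and 6 ⇒ 5.** The C5=C6 double bond is cut by metathesis logic, then the O–Si bond. The simplification is a plain vinyl group on the quaternary C4. The demand is cross-metathesis at a hindered vinyl group with E selectivity, leaving the trisubstituted enoate untouched.

**5 ⇒ 3 + 4.** The C3–C4 bond is cut. One step then creates the carbinol stereocentre, the quaternary C4 and the vinyl group from an achiral aldehyde and a C5 allene. The demand is reagent-controlled enantioselectivity for 3R and chemoselectivity for the aldehyde over the enoate.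

**3 ⇒ 1.** The isopropylidene C=C of 1 (the future C3 carbon) is cleaved. The (E)-C9=C10 alkene with its methyl and ester is bought ready-made. The demand is chemoselective cleavage of the electron-rich alkene beside the conjugated one.

## Other disconnections considered

**Alternative 1:** (first to come to mind) Cut C4–C5 and C9–C10, the biogenetic epoxy-polyene bicyclisation. Forward: titanocene(III)-mediated radical or Lewis-acid cationic cyclisation of (R)-10,11-epoxyfarnesyl acetate A1 to the hydroxy exo-methylene decalin A2, then C3 inversion, introduction of C6=C7 and etherification. The cyclisation ends at C8 and can deliver C8=C12, but C6 and C7 remain CH2. The second double bond would need a separate allylic oxidation at C7 and a regiocontrolled elimination towards C6 beside the exo-methylene, at least three redox steps each with a regiochemical choice. The C3 carbinol would also emerge equatorial, as in the chosen plan. The key step would leave the distinctive diene unsolved and the sequence would be longer.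

**Alternative 2:** Cut C6=C7 with transfer of C12, an endo-mode ring-closing enyne metathesis of the monocyclic 1,6-enyne A3 (C5 vinyl, C9 ethynyl). This would give the diene directly, but it forms no stereocentre: the C5/C10/C9 triad with its quaternary centre would have to be built on a cyclohexane first, which is the hard part. Ruthenium carbenes also intrinsically prefer exo closure of 1,6-enynes to a 1-vinylcyclopentene, so the required six-membered diene would rest on the disfavoured pathway.

**Alternative 3:** Cut the ring-B bonds made by a Robinson annulation, starting from (R)-Wieland–Miescher ketone A4 as the source of C10. Only C10 is set by that key step. C5, C9 and C3 each need their own stereocontrolled operation, and C4 dimethylation, C9 homologation, C8 methylenation and C6–C7 desaturation add a long train of functional-group steps. The diene would have to be assembled late beside an enolisable C9 carbonyl. Step economy is clearly worse than with a cycloaddition that delivers skeleton, triad and diene together.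

Key step: step 6

Remarks on the chemistry (assumptions):
- Methyl geranate is taken as the commercial (2E)-isomer; any (2Z)-material is removed chromatographically at 3 or 5.
- The iridium/(R)-SEGPHOS tert-prenylation is taken to give the 6R carbinol; should the sense of induction be opposite, the (S)-ligand is used and nothing else changes.
- Labels C1–C12 in the text are drimane labels (chain locants of 10: C1 = C11, C2 = C9, C3 = C10, C4 = C1, C5 = C2, C6 = C3, C7 = C4, C8 = C5, C9 = C6, C10 = C7, C11 = C8, C12 = C12); locants inside names are IUPAC locants.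

## Route

Step 1
Reactants: 1 methyl geranate [methyl (2E)-3,7-dimethylocta-2,6-dienoate]
Product: 3 methyl (2E)-3-methyl-6-oxohex-2-enoate, via secondary ozonide 2 (not isolated)
Conditions: O3 (1.0 equiv, Sudan Red 7B end point), CH2Cl2, −78 °C; then PPh3, −78 °C → rt
Reagents that add atoms: ozone, [O-][O+]=O
Why: Chemoselective ozonolysis: electrophilic ozone should take the electron-rich isopropylidene alkene far faster than the ester-conjugated C9=C10 alkene, the dye marks the end of the first cleavage, and PPh3 reduces the ozonide to the aldehyde; no stereocentre is formed and the (2E) geometry is untouched.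

Step 2
Reactants: 3 methyl (2E)-3-methyl-6-oxohex-2-enoate; 4 3-methylbuta-1,2-diene (1,1-dimethylallene)
Product: 5 methyl (2E,6R)-6-hydroxy-3,7,7-trimethylnona-2,8-dienoate
Conditions: cyclometalated Ir–(R)-SEGPHOS C,O-(4-chloro-3-nitrobenzoate) catalyst (5 mol %, from [Ir(cod)Cl]2, ligand and acid), Cs2CO3 (cat.), i-PrOH (2 equiv), toluene, 60 °C, sealed tube
Reagents that add atoms: none
Why: Iridium-catalysed transfer-hydrogenative carbonyl tert-prenylation: Ir–H from i-PrOH hydrometalates the allene to a 1,1-dimethyl-π-allyl iridium that adds to the aldehyde through its substituted terminus in a closed chair transition state, forming the C3–C4 bond, the quaternary C4 and the vinyl group; the chiral bisphosphine on the cyclometalated catalyst selects the aldehyde face and sets C3 (chain C6) as R, while the β,β-disubstituted enoate should be inert.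

Step 3
Reactants: 5 methyl (2E,6R)-6-hydroxy-3,7,7-trimethylnona-2,8-dienoate
Product: 6 methyl (2E,6R)-3,7,7-trimethyl-6-[(triethylsilyl)oxy]nona-2,8-dienoate
Conditions: TESOTf, 2,6-lutidine, CH2Cl2, −78 → 0 °C
Reagents that add atoms: triethylsilyl trifluoromethanesulfonate, CC[Si](CC)(CC)OS(=O)(=O)C(F)(F)F
Why: Silylation of a hindered secondary alcohol with the silyl triflate; TES is chosen because it should survive the alkylaluminium chloride of step 6 and can later be removed under buffered, non-basic conditions; the stereocentre is not touched.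

Step 4
Reactants: 6 methyl (2E,6R)-3,7,7-trimethyl-6-[(triethylsilyl)oxy]nona-2,8-dienoate; 7 2-ethenyl-4,4,5,5-tetramethyl-1,3,2-dioxaborolane (vinylboronic acid pinacol ester)
Product: 8 methyl (2E,6R,8E)-3,7,7-trimethyl-9-(4,4,5,5-tetramethyl-1,3,2-dioxaborolan-2-yl)-6-[(triethylsilyl)oxy]nona-2,8-dienoate
Conditions: Hoveyda–Grubbs II (2 × 5 mol %), 7 (5 equiv), toluene, 80 °C, argon sparge
Reagents that add atoms: none
Why: Olefin cross-metathesis: the vinyl group on the quaternary carbon should not homodimerise and is expected to cross with the excess vinylboronate to the thermodynamically favoured (E)-alkenylboronate (new C5=C6), while the trisubstituted conjugated alkene is not a metathesis substrate under these conditions.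

Step 5
Reactants: 8 methyl (2E,6R,8E)-3,7,7-trimethyl-9-(4,4,5,5-tetramethyl-1,3,2-dioxaborolan-2-yl)-6-[(triethylsilyl)oxy]nona-2,8-dienoate; 9 methyl prop-2-yn-1-yl carbonate
Product: 10 methyl (2E,6R,8E)-3,7,7-trimethyl-6-[(triethylsilyl)oxy]dodeca-2,8,10,11-tetraenoate
Conditions: Pd(PPh3)4 (5 mol %), THF, 50 °C
Reagents that add atoms: none
Why: Suzuki–Miyaura-type coupling of a propargylic carbonate with SN2′ transposition: oxidative addition with loss of CO2 gives an allenylpalladium methoxide, the methoxide activates the boronate for transmetalation, and reductive elimination should form the C6–C7 bond at the allene terminus with retention of the (E)-alkene, giving the vinylallene without added base.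

Step 6
Reactants: 10 methyl (2E,6R,8E)-3,7,7-trimethyl-6-[(triethylsilyl)oxy]dodeca-2,8,10,11-tetraenoate
Product: 11 methyl (1R,4aS,6R,8aR)-5,5,8a-trimethyl-2-methylidene-6-[(triethylsilyl)oxy]-1,2,4a,5,6,7,8,8a-octahydronaphthalene-1-carboxylate
Conditions: MeAlCl2 (1.1 equiv), CH2Cl2 (0.01 M), −78 → −20 °C
Reagents that add atoms: none
Why: Lewis-acid-promoted intramolecular Diels–Alder reaction of a vinylallene (type 1, fused mode); the closest known reaction types are the intramolecular vinylallene Diels–Alder reaction and the alkylaluminium-chloride-promoted cyclisation of (E)-3-methyl-2,8,10-trienoates and -trienals to angular-methyl trans-octalins. MeAlCl2 (also a proton scavenger) binds the ester carbonyl and lowers the LUMO of C9=C10, and the s-cis C5=C6–C7=C8 unit of the vinylallene adds suprafacially in a concerted, asynchronous [4+2] with the internal C5–C10 bond more advanced; the orthogonal C8=C12 π bond takes no part and emerges as the exocyclic methylene conjugated with the new C6=C7 bond. Ring B closes as the cycloaddition ring (bonds C5–C10 and C8–C9) and ring A as the six-membered ring spanned by the four-atom tether C4–C3–C2–C1, which adopts a chair. C9/C10: the (E)-geometry of the enoate places CO2Me and the C10 methyl cis, stereospecifically. C5/C10: the trans fusion follows from the endo transition state (Lewis-acid-bound ester under the diene, tether anti), the mode that Lewis acids reinforce for terminally activated (E)-dienophiles. Absolute sense: the C3 stereocentre sits in the chair tether with its OTES group equatorial, avoiding the syn-axial contacts with H-1ax and H-5 of the other chair, so the diene should add to the enoate face that gives 5S,9R,10R with 3R (silyloxy equatorial, cis to the C10 methyl). Regiochemistry is enforced by the tether, the quaternary C4 rules out a [1,5]-hydrogen shift of the vinylallene, the sp terminus has no inside substituent so the s-cis conformer is freely accessible, and the product diene is locked s-trans and cannot cycloadd further. The selectivities needed are endo over exo, secured by the Lewis-acid-bound ester, and one tether chair over the other, secured by the C3 silyloxy group.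

Step 7
Reactants: 11 methyl (1R,4aS,6R,8aR)-5,5,8a-trimethyl-2-methylidene-6-[(triethylsilyl)oxy]-1,2,4a,5,6,7,8,8a-octahydronaphthalene-1-carboxylate
Product: 12 methyl (1R,4aS,6R,8aR)-6-hydroxy-5,5,8a-trimethyl-2-methylidene-1,2,4a,5,6,7,8,8a-octahydronaphthalene-1-carboxylate
Conditions: HF·pyridine, pyridine, THF, 0 °C → rt
Reagents that add atoms: none
Why: Fluoride-mediated desilylation under pyridine-buffered conditions; the absence of free base should protect H-9 of the β,γ-unsaturated ester from enolisation and the mild acidity should leave the diene in place; no stereocentre is affected.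

Step 8
Reactants: 12 methyl (1R,4aS,6R,8aR)-6-hydroxy-5,5,8a-trimethyl-2-methylidene-1,2,4a,5,6,7,8,8a-octahydronaphthalene-1-carboxylate
Product: 13 methyl (1R,4aS,8aR)-5,5,8a-trimethyl-2-methylidene-6-oxo-1,2,4a,5,6,7,8,8a-octahydronaphthalene-1-carboxylate
Conditions: Dess–Martin periodinane, NaHCO3, CH2Cl2, 0 °C → rt
Reagents that add atoms: none
Why: Dess–Martin oxidation of the equatorial secondary alcohol to the C3 ketone under neutral buffered conditions that should not touch the diene or epimerise C9; the C3 stereocentre, having relayed chirality to the skeleton, is erased on purpose.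

Step 9
Reactants: 13 methyl (1R,4aS,8aR)-5,5,8a-trimethyl-2-methylidene-6-oxo-1,2,4a,5,6,7,8,8a-octahydronaphthalene-1-carboxylate
Product: 14 methyl (1R,4aS,6S,8aR)-6-hydroxy-5,5,8a-trimethyl-2-methylidene-1,2,4a,5,6,7,8,8a-octahydronaphthalene-1-carboxylate
Conditions: L-Selectride (1.2 equiv), THF, −78 °C; aqueous work-up
Reagents that add atoms: none
Why: Substrate-controlled ketone reduction with a bulky trialkylborohydride: the axial trajectory is blocked for a large hydride by the syn-axial hydrogens at C1 and C5, so hydride should arrive equatorially and give the axial 3S alcohol (cis to H-5), as in Selectride reductions of 4,4-dimethyl-3-oxo terpenoids to their 3-epi alcohols; the ester is not reduced at −78 °C.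

Step 10
Reactants: 14 methyl (1R,4aS,6S,8aR)-6-hydroxy-5,5,8a-trimethyl-2-methylidene-1,2,4a,5,6,7,8,8a-octahydronaphthalene-1-carboxylate
Product: 15 (2S,4aR,5R,8aS)-5-(hydroxymethyl)-1,1,4a-trimethyl-6-methylidene-1,2,3,4,4a,5,6,8a-octahydronaphthalen-2-ol
Conditions: DIBAL-H (3.5 equiv), CH2Cl2, −78 → 0 °C; Rochelle salt
Reagents that add atoms: none
Why: Hydride reduction of the ester to the primary C11 alcohol; the aluminium hydride is expected to reduce faster than it enolises, so C9 and the C8=C12 position should be preserved, and no stereocentre is formed.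

Step 11
Reactants: 15 (2S,4aR,5R,8aS)-5-(hydroxymethyl)-1,1,4a-trimethyl-6-methylidene-1,2,3,4,4a,5,6,8a-octahydronaphthalen-2-ol; 16 umbelliferone (7-hydroxy-2H-chromen-2-one)
Product: 17 7-{[(1R,4aS,6S,8aR)-6-hydroxy-5,5,8a-trimethyl-2-methylidene-1,2,4a,5,6,7,8,8a-octahydronaphthalen-1-yl]methoxy}-2H-chromen-2-one (target)
Conditions: PPh3, DIAD, THF, 0 °C → rt
Reagents that add atoms: none
Why: Mitsunobu etherification: the acidic phenol (pKa about 8) should displace the activated primary C11–OH, while the axial, neopentyl-type C3–OH is too hindered to form or react as an oxyphosphonium; no stereocentre is involved and the s-trans diene cannot act as a Diels–Alder diene towards the azodicarboxylate.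

## Compound list

1 | methyl geranate, methyl (2E)-3,7-dimethylocta-2,6-dienoate | COC(=O)/C=C(\C)CCC=C(C)C | starting material
2 | methyl (2E)-5-(5,5-dimethyl-1,2,4-trioxolan-3-yl)-3-methylpent-2-enoate (secondary ozonide) | COC(=O)/C=C(\C)CCC1OOC(C)(C)O1 | intermediate
3 | methyl (2E)-3-methyl-6-oxohex-2-enoate | COC(=O)/C=C(\C)CCC=O | intermediate
4 | 3-methylbuta-1,2-diene | CC(C)=C=C | starting material
5 | methyl (2E,6R)-6-hydroxy-3,7,7-trimethylnona-2,8-dienoate | COC(=O)/C=C(\C)CC[C@@H](O)C(C)(C)C=C | intermediate
6 | methyl (2E,6R)-3,7,7-trimethyl-6-[(triethylsilyl)oxy]nona-2,8-dienoate | COC(=O)/C=C(\C)CC[C@@H](O[Si](CC)(CC)CC)C(C)(C)C=C | intermediate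
7 | 2-ethenyl-4,4,5,5-tetramethyl-1,3,2-dioxaborolane | C=CB1OC(C)(C)C(C)(C)O1 | starting material
8 | methyl (2E,6R,8E)-3,7,7-trimethyl-9-(4,4,5,5-tetramethyl-1,3,2-dioxaborolan-2-yl)-6-[(triethylsilyl)oxy]nona-2,8-dienoate | COC(=O)/C=C(\C)CC[C@@H](O[Si](CC)(CC)CC)C(C)(C)/C=C/B1OC(C)(C)C(C)(C)O1 | intermediate
9 | methyl prop-2-yn-1-yl carbonate | COC(=O)OCC#C | starting material
10 | methyl (2E,6R,8E)-3,7,7-trimethyl-6-[(triethylsilyl)oxy]dodeca-2,8,10,11-tetraenoate | COC(=O)/C=C(\C)CC[C@@H](O[Si](CC)(CC)CC)C(C)(C)/C=C/C=C=C | intermediate
11 | methyl (1R,4aS,6R,8aR)-5,5,8a-trimethyl-2-methylidene-6-[(triethylsilyl)oxy]-1,2,4a,5,6,7,8,8a-octahydronaphthalene-1-carboxylate | C=C1C=C[C@@H]2C(C)(C)[C@H](O[Si](CC)(CC)CC)CC[C@@]2(C)[C@@H]1C(=O)OC | intermediate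
12 | methyl (1R,4aS,6R,8aR)-6-hydroxy-5,5,8a-trimethyl-2-methylidene-1,2,4a,5,6,7,8,8a-octahydronaphthalene-1-carboxylate | C=C1C=C[C@@H]2C(C)(C)[C@H](O)CC[C@@]2(C)[C@@H]1C(=O)OC | intermediate
13 | methyl (1R,4aS,8aR)-5,5,8a-trimethyl-2-methylidene-6-oxo-1,2,4a,5,6,7,8,8a-octahydronaphthalene-1-carboxylate | C=C1C=C[C@@H]2C(C)(C)C(=O)CC[C@@]2(C)[C@@H]1C(=O)OC | intermediate
14 | methyl (1R,4aS,6S,8aR)-6-hydroxy-5,5,8a-trimethyl-2-methylidene-1,2,4a,5,6,7,8,8a-octahydronaphthalene-1-carboxylate | C=C1C=C[C@@H]2C(C)(C)[C@@H](O)CC[C@@]2(C)[C@@H]1C(=O)OC | intermediate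
15 | (2S,4aR,5R,8aS)-5-(hydroxymethyl)-1,1,4a-trimethyl-6-methylidene-1,2,3,4,4a,5,6,8a-octahydronaphthalen-2-ol | C=C1C=C[C@@H]2C(C)(C)[C@@H](O)CC[C@@]2(C)[C@@H]1CO | intermediate
16 | umbelliferone, 7-hydroxy-2H-chromen-2-one | Oc1ccc2ccc(=O)oc2c1 | starting material
17 | 7-{[(1R,4aS,6S,8aR)-6-hydroxy-5,5,8a-trimethyl-2-methylidene-1,2,4a,5,6,7,8,8a-octahydronaphthalen-1-yl]methoxy}-2H-chromen-2-one | C=C1C=C[C@@H]2C(C)(C)[C@@H](O)CC[C@@]2(C)[C@@H]1COc1ccc2ccc(=O)oc2c1 | target

## Step count and least certain steps

Total step count: 11. Longest linear sequence: 11 steps (1 → 17); 4, 7, 9 and 16 are bought.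

**Step 6 (key step).** Three processes may erode it:
- leakage through the exo transition state to the cis-fused decalin;
- Lewis-acid-triggered oligomerisation of the allene, because the β,β-disubstituted ester is a sluggish dienophile and needs a fairly strong Lewis acid;
- incomplete π-facial control by the remote C3 silyloxy group. The two trans-fused adducts are diastereomers and separable at 11 or 12, but material would be lost.

Fallback: setting out from 10, the ester is reduced (DIBAL-H, −78 °C) to the allylic alcohol (2E,6R,8E)-3,7,7-trimethyl-6-[(triethylsilyl)oxy]dodeca-2,8,10,11-tetraen-1-ol F1 and oxidised (MnO2) to the enal (2E,6R,8E)-3,7,7-trimethyl-6-[(triethylsilyl)oxy]dodeca-2,8,10,11-tetraenal F2. An enal binds the milder Me2AlCl and should cyclise at −78 °C, where the endo preference of (E)-3-methyl trienals is strongest, to the aldehyde (1R,4aS,6R,8aR)-5,5,8a-trimethyl-2-methylidene-6-[(triethylsilyl)oxy]-1,2,4a,5,6,7,8,8a-octahydronaphthalene-1-carbaldehyde F3. This is oxidised at once (Pinnick: NaClO2, NaH2PO4, 2-methylbut-2-ene) to the acid (1R,4aS,6R,8aR)-5,5,8a-trimethyl-2-methylidene-6-[(triethylsilyl)oxy]-1,2,4a,5,6,7,8,8a-octahydronaphthalene-1-carboxylic acid F4 and methylated (TMSCHN2), which comes back to the route at 11.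

**Step 4.** Slow turnover and catalyst decay are the likely failure, because the vinyl group sits on a quaternary carbon beside a silyloxy-bearing carbon. Fallback: setting out from 6, Lemieux–Johnson cleavage (OsO4 cat., NaIO4, 2,6-lutidine) of the monosubstituted vinyl group, which should be osmylated faster than the electron-poor, more hindered enoate, gives the non-enolisable aldehyde methyl (2E,6R)-3,7,7-trimethyl-8-oxo-6-[(triethylsilyl)oxy]oct-2-enoate F5. Takai olefination (CHI3, CrCl2) gives the vinyl iodide methyl (2E,6R,8E)-9-iodo-3,7,7-trimethyl-6-[(triethylsilyl)oxy]nona-2,8-dienoate F6, and Stille coupling with tributyl(propa-1,2-dien-1-yl)stannane comes back to the route at 10, bypassing 8.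

**Step 5.** Coupling through the propargyl rather than the allenyl terminus (skipped enyne), protodeboronation, or further palladium chemistry of the product allene may compete. Fallback: setting out from 8, Suzuki–Miyaura coupling with 3-bromoprop-2-yn-1-ol gives the enynol methyl (2E,6R,8E)-12-hydroxy-3,7,7-trimethyl-6-[(triethylsilyl)oxy]dodeca-2,8-dien-10-ynoate F7. Its reductive 1,3-transposition (Myers allene synthesis: 2-nitrobenzenesulfonylhydrazide, PPh3, DEAD, −15 °C → rt; loss of sulfinic acid and retro-ene loss of N2) comes back to the route at 10.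

**Step 2.** Erosion of enantioselectivity, the wrong sense of induction, or base-mediated self-condensation and transesterification of the enolisable aldehyde may occur. Fallback: setting out from 3, Barbier prenylation (prenyl bromide, indium, THF/H2O; γ-attack) gives racemic methyl (2E)-6-hydroxy-3,7,7-trimethylnona-2,8-dienoate F8, which is oxidised (Dess–Martin) to the ketone methyl (2E)-3,7,7-trimethyl-6-oxonona-2,8-dienoate F9. CBS reduction ((S)-Me-CBS, catecholborane, −78 °C; the tertiary alkyl group acts as the large substituent) comes back to the route at 5 with the sense predictable from the oxazaborolidine model.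

**Step 11.** Azo-ene addition of DIAD to the diene, or sluggish displacement at the β-branched C11, may compete. Fallback: setting out from 15, selective sulfonylation of the primary alcohol (TsCl, pyridine, 0 °C) gives [(1R,4aS,6S,8aR)-6-hydroxy-5,5,8a-trimethyl-2-methylidene-1,2,4a,5,6,7,8,8a-octahydronaphthalen-1-yl]methyl 4-methylbenzenesulfonate F10. Williamson displacement with 16 (Cs2CO3, DMF, 60 °C) comes back to the route at 17.

## Further compounds

F1 | step 6 | (2E,6R,8E)-3,7,7-trimethyl-6-[(triethylsilyl)oxy]dodeca-2,8,10,11-tetraen-1-ol | OC/C=C(\C)CC[C@@H](O[Si](CC)(CC)CC)C(C)(C)/C=C/C=C=C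
F2 | step 6 | (2E,6R,8E)-3,7,7-trimethyl-6-[(triethylsilyl)oxy]dodeca-2,8,10,11-tetraenal | O=C/C=C(\C)CC[C@@H](O[Si](CC)(CC)CC)C(C)(C)/C=C/C=C=C
F3 | step 6 | (1R,4aS,6R,8aR)-5,5,8a-trimethyl-2-methylidene-6-[(triethylsilyl)oxy]-1,2,4a,5,6,7,8,8a-octahydronaphthalene-1-carbaldehyde | C=C1C=C[C@@H]2C(C)(C)[C@H](O[Si](CC)(CC)CC)CC[C@@]2(C)[C@@H]1C=O
F4 | step 6 | (1R,4aS,6R,8aR)-5,5,8a-trimethyl-2-methylidene-6-[(triethylsilyl)oxy]-1,2,4a,5,6,7,8,8a-octahydronaphthalene-1-carboxylic acid | C=C1C=C[C@@H]2C(C)(C)[C@H](O[Si](CC)(CC)CC)CC[C@@]2(C)[C@@H]1C(=O)O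
F5 | step 4 | methyl (2E,6R)-3,7,7-trimethyl-8-oxo-6-[(triethylsilyl)oxy]oct-2-enoate | COC(=O)/C=C(\C)CC[C@@H](O[Si](CC)(CC)CC)C(C)(C)C=O
F6 | step 4 | methyl (2E,6R,8E)-9-iodo-3,7,7-trimethyl-6-[(triethylsilyl)oxy]nona-2,8-dienoate | COC(=O)/C=C(\C)CC[C@@H](O[Si](CC)(CC)CC)C(C)(C)/C=C/I
F7 | step 5 | methyl (2E,6R,8E)-12-hydroxy-3,7,7-trimethyl-6-[(triethylsilyl)oxy]dodeca-2,8-dien-10-ynoate | COC(=O)/C=C(\C)CC[C@@H](O[Si](CC)(CC)CC)C(C)(C)/C=C/C#CCO
F8 | step 2 | methyl (2E)-6-hydroxy-3,7,7-trimethylnona-2,8-dienoate (racemic) | COC(=O)/C=C(\C)CCC(O)C(C)(C)C=C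
F9 | step 2 | methyl (2E)-3,7,7-trimethyl-6-oxonona-2,8-dienoate | COC(=O)/C=C(\C)CCC(=O)C(C)(C)C=C
F10 | step 11 | [(1R,4aS,6S,8aR)-6-hydroxy-5,5,8a-trimethyl-2-methylidene-1,2,4a,5,6,7,8,8a-octahydronaphthalen-1-yl]methyl 4-methylbenzenesulfonate | C=C1C=C[C@@H]2C(C)(C)[C@@H](O)CC[C@@]2(C)[C@@H]1COS(=O)(=O)c1ccc(C)cc1
A1 | alternative 1 | (2E,6E)-9-[(2R)-3,3-dimethyloxiran-2-yl]-3,7-dimethylnona-2,6-dien-1-yl acetate | CC(=O)OC/C=C(\C)CC/C=C(\C)CC[C@H]1OC1(C)C
A2 | alternative 1 | [(1R,4aS,6R,8aR)-6-hydroxy-5,5,8a-trimethyl-2-methylidenedecahydronaphthalen-1-yl]methyl acetate | C=C1CC[C@@H]2C(C)(C)[C@H](O)CC[C@@]2(C)[C@@H]1COC(C)=O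
A3 | alternative 2 | 7-{[(2R)-2-[(1R,2S,4S)-2-ethenyl-4-hydroxy-1,3,3-trimethylcyclohexyl]but-3-yn-1-yl]oxy}-2H-chromen-2-one | C=C[C@@H]3C(C)(C)[C@@H](O)CC[C@@]3(C)[C@@H](C#C)COc1ccc2ccc(=O)oc2c1
A4 | alternative 3 | (8aR)-8a-methyl-3,4,8,8a-tetrahydronaphthalene-1,6(2H,7H)-dione | C[C@@]12CCC(=O)C=C1CCCC2=O
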